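You take over two flasks, and the easy step comes first: no arrow below removes a living end, so [living end] counts every chain begun, and the length asked for (the number-average degree of polymerisation) is [monomer in chains] over [living end].

the same everywhere: protic impurity 0.250 mM; initiator 7.5 mol%; time 10 s

|  | free monomer |
|---|---|
| Tuesday's | 5.0 mM (fed, over 10 s) |
| Saturday's | 5.0 mM (fed, over 3.0 s) |

    free monomer + initiator → living end + monomer in chains (k1 = 7.8 /M/s)
    free monomer + living end → monomer in chains + living end, rate k2*[living end]*[free monomer] (k2 = 160 /M/s)
    protic impurity + free monomer → quenched substrate (k3 = 160 /M/s)

- which of the two ends with the longer chains by the average number of monomer units in a chain (chains begun, living or dead) ("neither" if they lie within 10%) (Tuesday's / Saturday's / neither)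
- average number of monomer units in a chain (chains begun, living or dead) at the end, Tuesday's
- average number of monomer units in a chain (chains begun, living or dead) at the end, Saturday's

When you come, expect Tuesday's flask to hold mostly free monomer: initiation alone gives it a half-life of 3.9 min, far longer than the 10 s run. Divide the rate of propagation by the rate of initiation and time drops out: each chain begun brings in G[living end]/[initiator] units, with G = 20.5, the propagation constant over the initiation constant, the growth ratio. Since [living end] and [initiator] sum to the initiator charge, integrating gives length = 1 + G(−ln f/(1 − f) − 1), where f is the fraction of initiator left. That fraction is the exponential of minus the initiation constant times the time integral of [free monomer].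

I reckon that integral from the steady feed, neglecting what the chains take. I also subtract the impurity's charge for the whole run, a rough allowance that overstates its toll: the half-life of 0.87 s supposes the whole charge of free monomer present at once, and the steady feed does not supply that. That leaves f at 83.9% on Tuesday's and 73.2% on Saturday's. I commit to 2.85 for Tuesday's, 4.37 for Saturday's, and longer chains in Saturday's. So leave both feed times alone: Saturday's quicker feed spends more initiator than Tuesday's, and the length follows f.

The forecast names Saturday's, with 2.9 (2.6 to 3.2) for Tuesday's and 4.3 (3.9 to 4.7) for Saturday's, holding that “each chain's growth scales with that integral”.

The simulation gives 2.91 for Tuesday's and 4.30 for Saturday's, so Saturday's ends longer. At 10.0 s, propagation ran ahead of initiation by 4.06 on Tuesday's, less than the 7.34 on Saturday's. In the flask Tuesday's left until 40 s, with 38.8% of the initiator standing, the same G gives 12.2 units, and the simulation reads 12.2.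

The constants stand for no real mixture; the flask was simulated.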